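Germacrane numbering; ring A is the ten-membered carbocycle, ring B the lactone, ring C the oxirane. The plan exploits the bare C9 methylene between carbinol C8 and the fully substituted C10 shared by rings A and C. Tracing ring C back to an E-C1=C10 alkene makes C9–C10 the sp3–sp2 bond of a homoallylic alcohol. Ring A is closed there by nickel-catalysed reductive coupling of a C10 alkenyl iodide with a C9 halohydrin carbon. This one operation forms the strained trans,trans-cyclodecadiene, keeps the alkene geometry and leaves O8 free for the angelate. The precursor is an open-chain α-methylene-γ-butyrolactone carrying C2, C6, C7 and C8; hydroxyl-directed epoxidation sets C1 and C10 afterwards.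

Key step: step 13

Remark 1: atom labels C1–C15 in all "Why" lines are the germacrane numbers of the target, also for open-chain compounds.
Remark 2 (assumption): the senses of induction of (S)-TRIP (step 3) and (R,R)-ProPhenol (step 5) are taken from the accepted transition-state models. The mirror-image catalyst would be used should the opposite sense be found.

Step 1
Reactants: 1 3-(trimethylsilyl)prop-2-yn-1-ol
Product: 3 (E)-3-(trimethylsilyl)but-2-en-1-ol, via cyclic sodium alkenylalanate 2 (not isolated)
Conditions: NaAlH2(OCH2CH2OMe)2, THF, 0 °C to rt; then CuI (0.2 equiv), MeI, 0 °C to rt; aq. potassium sodium tartrate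
Reagents that add atoms: sodium bis(2-methoxyethoxy)aluminium dihydride [Na+].[AlH2-](OCCOC)OCCOC (atoms stay in 2 only); iodomethane CI
Why: Alkoxide-directed trans-hydroalumination puts aluminium on the silyl-bearing carbon cis to CH2O (ring of 2), and copper-mediated methylation of the alkenylalanate with retention (trans-hydroalumination/alkylation) fixes methyl cis and silyl trans to the carbinol carbon, i.e. the later E-C1=C10 geometry.

Step 2
Reactants: 3 (E)-3-(trimethylsilyl)but-2-en-1-ol
Product: 4 (E)-3-(trimethylsilyl)but-2-enal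
Conditions: MnO2, CH2Cl2, rt
Reagents that add atoms: none
Why: MnO2 oxidation of a primary allylic alcohol is neutral and leaves the alkenylsilane and its geometry untouched.

Step 3
Reactants: 4 (E)-3-(trimethylsilyl)but-2-enal; 5 allenylboronic acid pinacol ester
Product: 6 (4S,5E)-6-(trimethylsilyl)hept-5-en-1-yn-4-ol
Conditions: (S)-TRIP [3,3'-bis(2,4,6-triisopropylphenyl)-BINOL hydrogen phosphate] (5 mol %), 4 Å MS, toluene, −20 °C; aq. work-up
Reagents that add atoms: none
Why: Chiral phosphoric acid-catalysed propargylation with an allenylboronate runs through a closed six-membered SE2' transition state, gives only the homopropargylic alcohol and sets C2 (S) by catalyst-controlled Si-face attack on the enal.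

Step 4
Reactants: 6 (4S,5E)-6-(trimethylsilyl)hept-5-en-1-yn-4-ol
Product: 7 (4S,5E)-4-(triethylsilyloxy)-6-(trimethylsilyl)hept-5-en-1-yne
Conditions: TESCl, imidazole, CH2Cl2, 0 °C
Reagents that add atoms: chlorotriethylsilane CC[Si](Cl)(CC)CC
Why: Standard silylation; the acid-labile TES group is chosen so that O2 can later be freed in the presence of the TBS ether at O15.

Step 5
Reactants: 7 (4S,5E)-4-(triethylsilyloxy)-6-(trimethylsilyl)hept-5-en-1-yne; 8 acrolein
Product: 10 (3S,7S,8E)-7-(triethylsilyloxy)-9-(trimethylsilyl)deca-1,8-dien-4-yn-3-ol, via methylzinc acetylide 9 (not isolated)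
Conditions: Me2Zn, (R,R)-ProPhenol (20 mol %), Ph3P=O (40 mol %), toluene, 0 °C; then 8 (excess), 0 °C; aq. work-up
Reagents that add atoms: dimethylzinc C[Zn]C (atoms stay in 9 only)
Why: Zinc–ProPhenol-catalysed asymmetric alkynylation is established for α,β-unsaturated aldehydes, tolerates silyl ethers and alkenylsilanes, and sets C6 by catalyst-controlled Re-face addition to acrolein, remote C2 having no say.

Step 6
Reactants: 10 (3S,7S,8E)-7-(triethylsilyloxy)-9-(trimethylsilyl)deca-1,8-dien-4-yn-3-ol
Product: 12 (3S,4Z,7S,8E)-5-iodo-7-(triethylsilyloxy)-9-(trimethylsilyl)deca-1,4,8-trien-3-ol, via cyclic sodium alkenylalanate 11 (not isolated)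
Conditions: NaAlH2(OCH2CH2OMe)2, THF, 0 °C to rt; EtOAc (destroys excess hydride); I2, THF, −78 °C; aq. Na2S2O3/potassium sodium tartrate
Reagents that add atoms: sodium bis(2-methoxyethoxy)aluminium dihydride [Na+].[AlH2-](OCCOC)OCCOC (atoms stay in 11 only); iodine II
Why: Alkoxide-directed trans-hydroalumination delivers hydride to C5 and aluminium to C4 cis to C6 (ring of 11) and iodinolysis with retention gives the Z-iodide, while the O-silylated C1=C10 unit and the vinyl group have no free directing hydroxyl and stay intact.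

Step 7
Reactants: 12 (3S,4Z,7S,8E)-5-iodo-7-(triethylsilyloxy)-9-(trimethylsilyl)deca-1,4,8-trien-3-ol; 13 (tributylstannyl)methanol
Product: 14 (3S,4Z,7S,8E)-5-(hydroxymethyl)-7-(triethylsilyloxy)-9-(trimethylsilyl)deca-1,4,8-trien-3-ol
Conditions: Pd(PPh3)4 (5 mol %), dioxane, 80 °C
Reagents that add atoms: none
Why: Stille hydroxymethylation of an alkenyl iodide proceeds with retention, so C15 ends up cis to C6 and C3 trans to it (the ring-trans C4=C5 geometry of the target), and the alkenylsilane is inert to zerovalent palladium.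

Step 8
Reactants: 14 (3S,4Z,7S,8E)-5-(hydroxymethyl)-7-(triethylsilyloxy)-9-(trimethylsilyl)deca-1,4,8-trien-3-ol
Product: 15 (3S,4Z,7S,8E)-5-(tert-butyldimethylsilyloxymethyl)-7-(triethylsilyloxy)-9-(trimethylsilyl)deca-1,4,8-trien-3-ol
Conditions: TBSCl (1.05 equiv), imidazole, CH2Cl2, −20 °C
Reagents that add atoms: tert-butylchlorodimethylsilane CC(C)(C)[Si](C)(C)Cl
Why: The primary allylic hydroxyl is silylated much faster than the hindered secondary bis-allylic one (chemoselective silylation).

Step 9
Reactants: 15 (3S,4Z,7S,8E)-5-(tert-butyldimethylsilyloxymethyl)-7-(triethylsilyloxy)-9-(trimethylsilyl)deca-1,4,8-trien-3-ol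
Product: 16 (3S,4Z,7S,8E)-5-(tert-butyldimethylsilyloxymethyl)-9-iodo-7-(triethylsilyloxy)deca-1,4,8-trien-3-ol
Conditions: NIS, MeCN, 0 °C, dark
Reagents that add atoms: N-iodosuccinimide O=C1CCC(=O)N1I
Why: Electrophilic ipso-iododesilylation in acetonitrile goes through the β-silyl cation with retention of geometry and is faster than attack on the oxygen-deactivated C4=C5 or the terminal vinyl group.

Step 10
Reactants: 16 (3S,4Z,7S,8E)-5-(tert-butyldimethylsilyloxymethyl)-9-iodo-7-(triethylsilyloxy)deca-1,4,8-trien-3-ol; 17 2-(bromomethyl)acrylic acid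
Product: 18 2-(bromomethyl)acrylate ester of 16 at O6
Conditions: DIC, DMAP (5 mol %), CH2Cl2, 0 °C
Reagents that add atoms: none
Why: Steglich-type carbodiimide esterification is neutral enough for the bis-allylic alcohol and, cold and with little DMAP, for the allylic bromide, and it does not touch C6.

Step 11
Reactants: 18 2-(bromomethyl)acrylate ester of 16 at O6
Product: 19 (5R)-3-(bromomethyl)-5-[(1Z,4S,5E)-2-(tert-butyldimethylsilyloxymethyl)-6-iodo-4-(triethylsilyloxy)hepta-1,5-dien-1-yl]furan-2(5H)-one
Conditions: second-generation Hoveyda–Grubbs catalyst (5 mol %), toluene, 70 °C, argon sparge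
Reagents that add atoms: none
Why: Ring-closing metathesis joins the only terminal vinyl group with the 1,1-disubstituted acrylate to the five-membered butenolide, the trisubstituted alkenes and the alkenyl iodide being inert, and the neutral medium avoids epimerisation at the acidic C6–H.

Step 12
Reactants: 19 bromomethylbutenolide; 20 chloroacetaldehyde (50 % aq. solution)
Product: 21 (4R,5R)-4-[(1R)-2-chloro-1-hydroxyethyl]-5-[(1Z,4S,5E)-2-(tert-butyldimethylsilyloxymethyl)-6-iodo-4-(triethylsilyloxy)hepta-1,5-dien-1-yl]-3-methylidenedihydrofuran-2(3H)-one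
Conditions: indium powder, THF/H2O, rt
Reagents that add atoms: none
Why: Indium Barbier 2-(alkoxycarbonyl)allylation, in which the allylindium reacts at its γ-carbon C7 anti to the C6 side chain (trans-lactone) through a chair whose ring-locked E-type allyl unit and equatorial CH2Cl give the anti-crotylation-type C7/C8 relationship required, unveils the C11=C13 methylene in the same step, and aqueous indium tolerates α-chloroaldehydes and alkenyl iodides.

Step 13
Reactants: 21 open-chain chlorohydrin alkenyl iodide
Product: 23 (2S,6R,7R,8S)-15-(tert-butyldimethylsilyloxy)-8-hydroxy-2-(triethylsilyloxy)germacra-1(10)E,4Z,11(13)-trien-12,6-olide, via iodohydrin 22 (not isolated)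
Conditions: NaI (3 equiv), DMA, 50 °C; this solution added by syringe pump (12 h) to NiBr2·DME (30 mol %), 4,4'-di-tert-butyl-2,2'-bipyridine (36 mol %), manganese powder (5 equiv), DMA, 40 °C, final 2 mM
Reagents that add atoms: sodium iodide [Na+].[I-] (iodine stays in 22 only)
Why: Proposed new method: the closest known reaction type is the nickel-catalysed reductive cross-electrophile coupling of alkenyl or aryl halides with primary alkyl halides, including the iodide-cocatalysed coupling of terminal epoxides that runs through iodohydrins, known between two molecules but not for closing a medium ring. Finkelstein exchange turns 21 into 22; zerovalent nickel inserts into the C10–I bond with retention, monovalent nickel abstracts iodine from C9, the primary β-hydroxyalkyl radical is caught by the tethered divalent alkenylnickel, and reductive elimination from trivalent nickel forms C9–C10 while manganese returns the catalyst. The only ring closed is ring A, formed by reductive elimination out of an eleven-membered nickelacycle, an endo closure in which both reacting carbons end up in the ring. No stereocentre is created: the E geometry of C1=C10 is carried over from the alkenyl iodide, and C2, C6, C7 and C8 are spectators. The step needs cross- over homo-coupling and ring closure over oligomerisation, which the different activation modes of the sp2 and sp3 C–I bonds, slow addition at high dilution and the pre-folding by the trans-substituted ring B and the two rigid alkenes secure. It also needs the radical to spare the C11=C13 acceptor, which holds because attack on C13 would be a disfavoured 5-endo closure and bimolecular addition is suppressed by dilution, and a β-hydroxy radical does not fragment as a β-oxygenated organometal would.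

Step 14
Reactants: 23 macrocyclic C8 alcohol; 24 angelic acid
Product: 26 (2S,6R,7R,8S)-8-angeloyloxy-15-(tert-butyldimethylsilyloxy)-2-(triethylsilyloxy)germacra-1(10)E,4Z,11(13)-trien-12,6-olide, via mixed anhydride 25 (not isolated)
Conditions: 24, 2,4,6-trichlorobenzoyl chloride, Et3N, toluene, rt; then 23, 75 °C
Reagents that add atoms: 2,4,6-trichlorobenzoyl chloride O=C(Cl)c1c(Cl)cc(Cl)cc1Cl (atoms stay in 25 only)
Why: Acylation with the mixed 2,4,6-trichlorobenzoic anhydride without a nucleophilic catalyst (Yamaguchi-type esterification) is the established way to make angelates of hindered alcohols without Z-to-E isomerisation, and O8 is the only free hydroxyl.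

Step 15
Reactants: 26 bis-silylated macrocyclic angelate
Product: 27 (2S,6R,7R,8S)-8-angeloyloxy-15-(tert-butyldimethylsilyloxy)-2-hydroxygermacra-1(10)E,4Z,11(13)-trien-12,6-olide
Conditions: PPTS (cat.), MeOH/CH2Cl2, 0 °C
Reagents that add atoms: none
Why: Mild acid methanolysis cleaves the secondary TES ether far faster than the primary TBS ether and is too weak to trigger transannular cyclisation of the diene.

Step 16
Reactants: 27 C2 allylic alcohol
Product: 28 (1R,2S,6R,7R,8S,10R)-8-angeloyloxy-15-(tert-butyldimethylsilyloxy)-1,10-epoxy-2-hydroxygermacra-4Z,11(13)-dien-12,6-olide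
Conditions: mCPBA (1.05 equiv), CH2Cl2/aq. pH 7 phosphate buffer, −20 to 0 °C
Reagents that add atoms: 3-chloroperoxybenzoic acid O=C(OO)c1cccc(Cl)c1
Why: Hydroxyl-directed peracid epoxidation (Henbest type), in which allylic 1,3-strain with the C14 methyl keeps H2 in the alkene plane and O2–H on the outer, only open face of the trans-cycloalkene in ring A, delivers oxygen by hydrogen bonding to give the (1R,10R)-oxirane, while C4=C5 (two allylic C–O bonds, no free hydroxyl), C11=C13 and the angelate are electron-poor.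

Step 17
Reactants: 28 O15-TBS epoxide
Product: 29 target, (1R,2S,6R,7R,8S,10R)-8-angeloyloxy-1,10-epoxy-2,15-dihydroxygermacra-4Z,11(13)-dien-12,6-olide
Conditions: HF·pyridine, pyridine, THF, 0 °C
Reagents that add atoms: none
Why: Pyridine-buffered HF·pyridine removes a primary allylic TBS ether under conditions that epoxides, angelates and α-methylene lactones tolerate.

Compound list
1 | 3-(trimethylsilyl)prop-2-yn-1-ol | C[Si](C)(C)C#CCO | starting material
2 | cyclic sodium alkenylalanate from 1 (five-membered O–Al–C=C ring, two 2-methoxyethoxy ligands) | [Na+].COCCO[Al-]1(OCCOC)OCC=C1[Si](C)(C)C | intermediate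
3 | (E)-3-(trimethylsilyl)but-2-en-1-ol | OC/C=C(\C)[Si](C)(C)C | intermediate
4 | (E)-3-(trimethylsilyl)but-2-enal | O=C/C=C(\C)[Si](C)(C)C | intermediate
5 | allenylboronic acid pinacol ester | C=C=CB1OC(C)(C)C(C)(C)O1 | starting material
6 | (4S,5E)-6-(trimethylsilyl)hept-5-en-1-yn-4-ol | C#CC[C@H](O)/C=C(\C)[Si](C)(C)C | intermediate
7 | (4S,5E)-4-(triethylsilyloxy)-6-(trimethylsilyl)hept-5-en-1-yne | C#CC[C@H](O[Si](CC)(CC)CC)/C=C(\C)[Si](C)(C)C | intermediate
8 | acrolein | C=CC=O | starting material
9 | methylzinc acetylide of 7 | C[Zn]C#CC[C@H](O[Si](CC)(CC)CC)/C=C(\C)[Si](C)(C)C | intermediate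
10 | (3S,7S,8E)-7-(triethylsilyloxy)-9-(trimethylsilyl)deca-1,8-dien-4-yn-3-ol | O[C@@H](C=C)C#CC[C@H](O[Si](CC)(CC)CC)/C=C(\C)[Si](C)(C)C | intermediate
11 | cyclic sodium alkenylalanate from 10 (Al on C4, O6–Al ring) | [Na+].COCCO[Al-]1(OCCOC)O[C@@H](C=C)C=C1C[C@H](O[Si](CC)(CC)CC)/C=C(\C)[Si](C)(C)C | intermediate
12 | (3S,4Z,7S,8E)-5-iodo-7-(triethylsilyloxy)-9-(trimethylsilyl)deca-1,4,8-trien-3-ol | O[C@@H](C=C)/C=C(\I)C[C@H](O[Si](CC)(CC)CC)/C=C(\C)[Si](C)(C)C | intermediate
13 | (tributylstannyl)methanol | CCCC[Sn](CCCC)(CCCC)CO | starting material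
14 | (3S,4Z,7S,8E)-5-(hydroxymethyl)-7-(triethylsilyloxy)-9-(trimethylsilyl)deca-1,4,8-trien-3-ol | O[C@@H](C=C)/C=C(\CO)C[C@H](O[Si](CC)(CC)CC)/C=C(\C)[Si](C)(C)C | intermediate
15 | (3S,4Z,7S,8E)-5-(tert-butyldimethylsilyloxymethyl)-7-(triethylsilyloxy)-9-(trimethylsilyl)deca-1,4,8-trien-3-ol | O[C@@H](C=C)/C=C(\CO[Si](C)(C)C(C)(C)C)C[C@H](O[Si](CC)(CC)CC)/C=C(\C)[Si](C)(C)C | intermediate
16 | (3S,4Z,7S,8E)-5-(tert-butyldimethylsilyloxymethyl)-9-iodo-7-(triethylsilyloxy)deca-1,4,8-trien-3-ol | O[C@@H](C=C)/C=C(\CO[Si](C)(C)C(C)(C)C)C[C@H](O[Si](CC)(CC)CC)/C=C(\C)I | intermediate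
17 | 2-(bromomethyl)acrylic acid | C=C(CBr)C(=O)O | starting material
18 | 2-(bromomethyl)acrylate of 16 (3S,4Z,7S,8E) | C=C(CBr)C(=O)O[C@@H](C=C)/C=C(\CO[Si](C)(C)C(C)(C)C)C[C@H](O[Si](CC)(CC)CC)/C=C(\C)I | intermediate
19 | (5R)-3-(bromomethyl)-5-[(1Z,4S,5E)-2-(tert-butyldimethylsilyloxymethyl)-6-iodo-4-(triethylsilyloxy)hepta-1,5-dien-1-yl]furan-2(5H)-one | O=C1O[C@@H](C=C1CBr)/C=C(\CO[Si](C)(C)C(C)(C)C)C[C@H](O[Si](CC)(CC)CC)/C=C(\C)I | intermediate
20 | chloroacetaldehyde | ClCC=O | starting material
21 | (4R,5R)-4-[(1R)-2-chloro-1-hydroxyethyl]-5-[(1Z,4S,5E)-2-(tert-butyldimethylsilyloxymethyl)-6-iodo-4-(triethylsilyloxy)hepta-1,5-dien-1-yl]-3-methylidenedihydrofuran-2(3H)-one | C=C1C(=O)O[C@H](/C=C(\CO[Si](C)(C)C(C)(C)C)C[C@H](O[Si](CC)(CC)CC)/C=C(\C)I)[C@H]1[C@@H](O)CCl | intermediate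
22 | iodohydrin analogue of 21, (1R)-1-hydroxy-2-iodoethyl at C7 | C=C1C(=O)O[C@H](/C=C(\CO[Si](C)(C)C(C)(C)C)C[C@H](O[Si](CC)(CC)CC)/C=C(\C)I)[C@H]1[C@@H](O)CI | intermediate
23 | (2S,6R,7R,8S)-15-(tert-butyldimethylsilyloxy)-8-hydroxy-2-(triethylsilyloxy)germacra-1(10)E,4Z,11(13)-trien-12,6-olide | C=C1C(=O)O[C@@H]2/C=C(\CO[Si](C)(C)C(C)(C)C)C[C@H](O[Si](CC)(CC)CC)/C=C(\C)C[C@H](O)[C@@H]12 | intermediate
24 | angelic acid, (Z)-2-methylbut-2-enoic acid | OC(=O)/C(C)=C\C | starting material
25 | angelic 2,4,6-trichlorobenzoic anhydride | O=C(OC(=O)/C(C)=C\C)c1c(Cl)cc(Cl)cc1Cl | intermediate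
26 | (2S,6R,7R,8S)-8-angeloyloxy-15-(tert-butyldimethylsilyloxy)-2-(triethylsilyloxy)germacra-1(10)E,4Z,11(13)-trien-12,6-olide | C=C1C(=O)O[C@@H]2/C=C(\CO[Si](C)(C)C(C)(C)C)C[C@H](O[Si](CC)(CC)CC)/C=C(\C)C[C@H](OC(=O)/C(C)=C\C)[C@@H]12 | intermediate
27 | (2S,6R,7R,8S)-8-angeloyloxy-15-(tert-butyldimethylsilyloxy)-2-hydroxygermacra-1(10)E,4Z,11(13)-trien-12,6-olide | C=C1C(=O)O[C@@H]2/C=C(\CO[Si](C)(C)C(C)(C)C)C[C@H](O)/C=C(\C)C[C@H](OC(=O)/C(C)=C\C)[C@@H]12 | intermediate
28 | (1R,2S,6R,7R,8S,10R)-8-angeloyloxy-15-(tert-butyldimethylsilyloxy)-1,10-epoxy-2-hydroxygermacra-4Z,11(13)-dien-12,6-olide | C=C1C(=O)O[C@@H]2/C=C(\CO[Si](C)(C)C(C)(C)C)C[C@H](O)[C@H]3O[C@]3(C)C[C@H](OC(=O)/C(C)=C\C)[C@@H]12 | intermediate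
29 | EANPDB:COMP_00180, (1R,2S,6R,7R,8S,10R)-8-angeloyloxy-1,10-epoxy-2,15-dihydroxygermacra-4Z,11(13)-dien-12,6-olide | C=C1C(=O)O[C@@H]2/C=C(\CO)C[C@H](O)[C@H]3O[C@]3(C)C[C@H](OC(=O)/C(C)=C\C)[C@@H]12 | target

Total step count: 17. Longest linear sequence: 17 steps (from 1).

Steps most likely to fail

Step 13 (ring closure, proposed new method). Hydrodehalogenation, oligomerisation, or interception of the alkenylnickel or the C9 radical by the C11=C13 acceptor may outrun closure of the strained ring. The fallback uses known chemistry only. The C9–C10 bond is made between two molecules, and ring A is then closed at C7–C8 by the macrocyclic allylation established for germacranolides.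
- It sets out from 16. Nickel-catalysed reductive coupling with bromoacetaldehyde dimethyl acetal (NiBr2·DME, 4,4'-di-tert-butyl-2,2'-bipyridine, NaI, manganese powder, DMA) gives the C8 dimethyl acetal F1.
- Esterification with 17 under the conditions of step 10 gives the bromomethylacrylate F2.
- Ring-closing metathesis under the conditions of step 11 gives the bromomethylbutenolide acetal F3.
- TESOTf/2,4,6-collidine followed by water frees the β,γ-unsaturated aldehyde F4 without loss of the silyl ethers.
- CrCl2 in THF/DMF under high dilution (intramolecular Nozaki–Hiyama allylation through the same chair as in step 12) closes C7–C8. The fallback comes back to the route at 23.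

Step 12 (Barbier addition). Four things may go wrong: reductive loss of chloride from the aldehyde at the metal surface, sluggish reaction of the aldehyde hydrate, erosion of the simple diastereoselectivity, or acyl migration from O6 to O8. The fallback brings in C8–C9 without a halogen and installs the leaving group afterwards.
- It sets out from 19. Aqueous indium Barbier addition to glycolaldehyde (from its commercial dimer) gives the C8,C9-diol F5; the free hydroxyl of the aldehyde can chelate indium.
- Bu2SnO-catalysed tosylation (TsCl, Et3N) of the primary hydroxyl gives the C9 tosylate F6.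
- NaI in DMA converts F6 into the iodohydrin. The fallback comes back to the route at 22.

Step 14 (angeloylation). Slow acylation of the hindered macrocyclic alcohol may leave time for Z-to-E isomerisation of the acyl group or for translactonisation to O8. The fallback changes the order of events.
- It sets out from 21. The open-chain, less encumbered O8 is acylated with 25 to give the chlorohydrin angelate F7.
- NaI in DMA gives the iodide angelate F8.
- F8 is cyclised under the conditions of step 13 with the ester already in place. The fallback comes back to the route at 26.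

Further compounds
F1 | step 13 | (3S,4Z,7S,8E)-5-(tert-butyldimethylsilyloxymethyl)-11,11-dimethoxy-9-methyl-7-(triethylsilyloxy)undeca-1,4,8-trien-3-ol | O[C@@H](C=C)/C=C(\CO[Si](C)(C)C(C)(C)C)C[C@H](O[Si](CC)(CC)CC)/C=C(\C)CC(OC)OC
F2 | step 13 | 2-(bromomethyl)acrylate of F1 | C=C(CBr)C(=O)O[C@@H](C=C)/C=C(\CO[Si](C)(C)C(C)(C)C)C[C@H](O[Si](CC)(CC)CC)/C=C(\C)CC(OC)OC
F3 | step 13 | (5R)-3-(bromomethyl)butenolide carrying the C8 dimethyl acetal side chain | O=C1O[C@@H](C=C1CBr)/C=C(\CO[Si](C)(C)C(C)(C)C)C[C@H](O[Si](CC)(CC)CC)/C=C(\C)CC(OC)OC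
F4 | step 13 | (5R)-3-(bromomethyl)butenolide carrying the C8 aldehyde side chain | O=C1O[C@@H](C=C1CBr)/C=C(\CO[Si](C)(C)C(C)(C)C)C[C@H](O[Si](CC)(CC)CC)/C=C(\C)CC=O
F5 | step 12 | C8,C9-diol analogue of 21, (1R)-1,2-dihydroxyethyl at C7 | C=C1C(=O)O[C@H](/C=C(\CO[Si](C)(C)C(C)(C)C)C[C@H](O[Si](CC)(CC)CC)/C=C(\C)I)[C@H]1[C@@H](O)CO
F6 | step 12 | C9 4-toluenesulfonate of F5 | C=C1C(=O)O[C@H](/C=C(\CO[Si](C)(C)C(C)(C)C)C[C@H](O[Si](CC)(CC)CC)/C=C(\C)I)[C@H]1[C@@H](O)COS(=O)(=O)c1ccc(C)cc1
F7 | step 14 | O8-angelate of chlorohydrin 21 | C=C1C(=O)O[C@H](/C=C(\CO[Si](C)(C)C(C)(C)C)C[C@H](O[Si](CC)(CC)CC)/C=C(\C)I)[C@H]1[C@@H](OC(=O)/C(C)=C\C)CCl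
F8 | step 14 | O8-angelate of iodohydrin 22 | C=C1C(=O)O[C@H](/C=C(\CO[Si](C)(C)C(C)(C)C)C[C@H](O[Si](CC)(CC)CC)/C=C(\C)I)[C@H]1[C@@H](OC(=O)/C(C)=C\C)CI
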